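**Retrosynthetic overview**

1. Target ⇒ side-chain C7'' carbonyl reduction (threo), C8''–O–C4 ether by SN2 of a phenol on a lactate-derived (S)-α-tosyloxy ketone, and one O-methylation; this leads back to a C2-symmetric bisphenol tetrahydrofuran (THF) lignan plus one C6C3 keto tosylate.
2. THF ring ⇒ one oxygen atom plus an 8–8'-linked bis-benzylic dielectrophile. This is the laboratory form of the presumed biosynthetic ring closure (8–8' bis-quinone methide taking up water at C7 and C7'). The dielectrophile is a (1R,4R)-dimesylate of fixed configuration, so both C–O bonds form with inversion and each aryl ends up cis to its neighbouring methyl.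
3. Dimesylate ⇒ (1R,2R,3R,4R)-diol ⇒ racemic (2R*,3R*)-1,4-diketone, whose enantiomers are sorted by a reagent-controlled reduction.
4. Diketone ⇒ oxidative 8–8' dimerisation of the enolate of propiovanillone tosylate (two C6C3 units joined at C8, as in lignan biosynthesis).
5. Ring order: the THF is the only ring made (step 5), after the C8–C8' bond and both carbinol centres are in place; all arene rings are bought.

Assumption: propiovanillone, ethyl (S)-lactate and 0.5 M 3,4-dimethoxyphenylmagnesium bromide in THF are bought; where one reagent does the same job at both homotopic ends of a C2-symmetric compound (steps 3, 4, 6) the half-converted species is not numbered.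

Numbering used in the text: THF carbons C7, C8, C8', C7'; side chain C7'', C8''.

**Route**

Step 1
Reactants: 1 propiovanillone [1-(4-hydroxy-3-methoxyphenyl)propan-1-one]
Product: 2 2-methoxy-4-propanoylphenyl 4-methylbenzenesulfonate
Conditions: TsCl (1.1 equiv), K2CO3 (2 equiv), acetone, rt
Reagents that add atoms: 4-methylbenzenesulfonyl chloride (TsCl), Cc1ccc(cc1)S(Cl)(=O)=O
Why: Phenol O-sulfonylation; the tosylate turns the para oxygen from a donor into an acceptor, which later keeps the benzylic mesylates from ionising, and it survives amide bases and borane (no stereocentre involved).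

Step 2
Reactants: 2 (two molecules)
Product: 4 racemic (2R*,3R*)-2,3-dimethyl-1,4-bis[3-methoxy-4-(tosyloxy)phenyl]butane-1,4-dione, via lithium enolate 3 (not isolated)
Conditions: lithium diisopropylamide (1.05 equiv), THF, −78 °C; CuCl2 (1.1 equiv), DMF, −78 °C → rt; crystallisation/chromatography to part the (2R*,3R*) isomer from meso (meso recycled: DBU, toluene, 60 °C)
Reagents that add atoms: none
Why: Saegusa-type oxidative enolate homocoupling (one-electron oxidation by divalent copper, C8–C8' bond formed as in the biosynthetic 8–8' radical coupling); C8/C8' arise as a racemic (2R*,3R*)/meso mixture, from which the racemic isomer is taken on.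

Step 3
Reactants: 4
Product: 5 (1R,2R,3R,4R)-2,3-dimethyl-1,4-bis[3-methoxy-4-(tosyloxy)phenyl]butane-1,4-diol
Conditions: Me-CBS [tetrahydro-1-methyl-3,3-diphenyl-1H,3H-pyrrolo[1,2-c][1,3,2]oxazaborole] (20 mol %) of the handedness that furnishes the (R)-carbinols, BH3·SMe2 (2.2 equiv), THF, 0 °C → rt; MeOH; chromatography (at most 50 % from racemic 4)
Reagents that add atoms: none
Why: Corey–Bakshi–Shibata reduction: the catalyst delivers hydride to the same face of every aryl ketone (aryl as large group) to give (R)-carbinols, which in the (2R,3R)-enantiomer coincides with the Felkin–Anh (1,2-anti) preference and gives 5, whereas the (2S,3S)-enantiomer is turned into the separable (1R,2S,3S,4R)-diastereomer, and two reagent-controlled events per molecule keep the ee of 5 high.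

Step 4
Reactants: 5
Product: 6 (1R,2R,3R,4R)-2,3-dimethyl-1,4-bis[3-methoxy-4-(tosyloxy)phenyl]butane-1,4-diyl dimethanesulfonate
Conditions: Ms2O (2.4 equiv), iPr2NEt (3 equiv), CH2Cl2, −20 °C; cold aqueous wash, used at once
Reagents that add atoms: methanesulfonic anhydride (Ms2O), CS(=O)(=O)OS(C)(=O)=O
Why: O-sulfonylation with retention at both carbinol carbons (C–O bonds untouched); the anhydride brings no chloride that could substitute, and the acceptor-substituted rings keep the secondary benzylic mesylates from ionising, as with known 1,4-diaryl-1,4-butanediol dimesylates.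

Step 5
Reactants: 6
Product: 9 (2S,3R,4R,5S)-3,4-dimethyl-2,5-bis[3-methoxy-4-(tosyloxy)phenyl]tetrahydrofuran (2,3-cis, 3,4-trans, 4,5-cis), via silyl ether mesylate 7 (not isolated), via alkoxide mesylate 8 (not isolated)
Conditions: KOSiMe3 (2.5 equiv), THF–DMF 4:1, −20 °C → rt
Reagents that add atoms: potassium trimethylsilanolate (KOSiMe3), C[Si](C)(C)[O-].[K+]
Why: Proposed new method: the weakly basic silanolate oxygen displaces one secondary benzylic mesylate by SN2 (inversion, R to S), a second silanolate strips the trimethylsilyl group at silicon (giving (Me3Si)2O) and the freed alkoxide closes the ring by 5-exo-tet SN2 on the other mesylate (second inversion), so one oxygen atom bridges C7 and C7' as water does in the biosynthetic capture of the 8–8' bis-quinone methide, but on sp3 centres of fixed configuration, which puts each aryl cis to its neighbouring methyl (a planar quinone methide would close trans); closest known reaction type: double SN2 cyclisation of 1,4-diaryl-1,4-butanediol dimesylates with primary amines or Na2S to trans-2,5-diaryl pyrrolidines and thiolanes.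

Step 6
Reactants: 9
Product: 10 4,4'-[(2S,3R,4R,5S)-3,4-dimethyltetrahydrofuran-2,5-diyl]bis(2-methoxyphenol)
Conditions: KOH (6 equiv), MeOH–THF–H2O, 60 °C; aq. HCl to pH 5
Reagents that add atoms: none
Why: Sulfonate ester cleavage by hydroxide/methoxide attack at sulfur frees both phenols; the saturated 2,5-diaryl THF has no enolisable position and its ring ether is not a leaving group at 60 °C, so the four stereocentres are untouched.

Step 7
Reactants: 11 ethyl (S)-lactate
Product: 12 (S)-2-hydroxy-1-(pyrrolidin-1-yl)propan-1-one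
Conditions: pyrrolidine (1.5 equiv), neat, rt, 3 d
Reagents that add atoms: pyrrolidine, C1CCNC1
Why: Ester aminolysis under neutral conditions; the α-hydroxy stereocentre is not enolised and stays (S).

Step 8
Reactants: 12 (S)-2-hydroxy-1-(pyrrolidin-1-yl)propan-1-one; 13 3,4-dimethoxyphenylmagnesium bromide
Product: 14 (S)-1-(3,4-dimethoxyphenyl)-2-hydroxypropan-1-one
Conditions: 13 (2.5 equiv), THF, −20 °C → rt; aq. HCl (1 M), 0 °C
Reagents that add atoms: none
Why: Grignard acylation with a tertiary amide: after deprotonation of the hydroxyl, the magnesium-chelated tetrahedral adduct holds until work-up (Weinreb-type behaviour), so addition stops at the ketone and the stereocentre is not touched.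

Step 9
Reactants: 14
Product: 15 (S)-1-(3,4-dimethoxyphenyl)-1-oxopropan-2-yl 4-methylbenzenesulfonate
Conditions: TsCl (1.2 equiv), Et3N (1.5 equiv), DMAP (5 mol %), CH2Cl2, 0 °C
Reagents that add atoms: 4-methylbenzenesulfonyl chloride (TsCl), Cc1ccc(cc1)S(Cl)(=O)=O
Why: O-tosylation with retention (C–O bond not broken), run cold and briefly so the α-keto stereocentre is not enolised.

Step 10
Reactants: 10 bisphenol; 15 (S)-keto tosylate
Product: 17 (R)-1-(3,4-dimethoxyphenyl)-2-{4-[(2S,3R,4R,5S)-5-(3,4-dimethoxyphenyl)-3,4-dimethyltetrahydrofuran-2-yl]-2-methoxyphenoxy}propan-1-one, via monophenol keto ether 16 (not isolated)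
Conditions: 15 (1.0 equiv), K2CO3 (3 equiv), 18-crown-6 (10 mol %), MeCN, rt; then MeI (5 equiv), rt (statistical, about 45 % at best)
Reagents that add atoms: iodomethane (MeI), CI
Why: Williamson ether synthesis: phenoxide SN2 at the α-keto secondary tosylate with inversion sets C8'' as (R) (the tosylate anion cannot re-attack, so no erosion), on one of the two homotopic phenols, and the remaining phenol is O-methylated in the same pot.

Step 11
Reactants: 17
Product: 18 target, (1R,2R)-1-(3,4-dimethoxyphenyl)-2-{4-[(2S,3R,4R,5S)-5-(3,4-dimethoxyphenyl)-3,4-dimethyltetrahydrofuran-2-yl]-2-methoxyphenoxy}propan-1-ol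
Conditions: (R)-Me-CBS [(R)-tetrahydro-1-methyl-3,3-diphenyl-1H,3H-pyrrolo[1,2-c][1,3,2]oxazaborole] (0.5 equiv), BH3·SMe2 (1.2 equiv), THF, −20 °C; MeOH
Reagents that add atoms: none
Why: Corey–Bakshi–Shibata reduction: the (R)-catalyst (aryl as large group) and the Felkin–Anh model (aryloxy group anti to the incoming hydride) both favour the (7''R) carbinol, giving the threo (7''R,8''R) ether alcohol.

**Compound list**

1 | propiovanillone, 1-(4-hydroxy-3-methoxyphenyl)propan-1-one | CCC(=O)c1ccc(O)c(OC)c1 | starting material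
2 | 2-methoxy-4-propanoylphenyl 4-methylbenzenesulfonate | CCC(=O)c1ccc(OS(=O)(=O)c2ccc(C)cc2)c(OC)c1 | intermediate
3 | lithium (Z)-enolate of 2 | C/C=C(\[O-])c1ccc(OS(=O)(=O)c2ccc(C)cc2)c(OC)c1.[Li+] | intermediate (not isolated)
4 | racemic (2R*,3R*)-2,3-dimethyl-1,4-bis[3-methoxy-4-(tosyloxy)phenyl]butane-1,4-dione (2R,3R enantiomer drawn) | Cc1ccc(cc1)S(=O)(=O)Oc1ccc(cc1OC)C(=O)[C@H](C)[C@@H](C)C(=O)c1ccc(OS(=O)(=O)c2ccc(C)cc2)c(OC)c1 | intermediate
5 | (1R,2R,3R,4R)-2,3-dimethyl-1,4-bis[3-methoxy-4-(tosyloxy)phenyl]butane-1,4-diol | Cc1ccc(cc1)S(=O)(=O)Oc1ccc(cc1OC)[C@H](O)[C@H](C)[C@@H](C)[C@@H](O)c1ccc(OS(=O)(=O)c2ccc(C)cc2)c(OC)c1 | intermediate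
6 | (1R,2R,3R,4R)-dimesylate of 5 | Cc1ccc(cc1)S(=O)(=O)Oc1ccc(cc1OC)[C@H](OS(C)(=O)=O)[C@H](C)[C@@H](C)[C@@H](OS(C)(=O)=O)c1ccc(OS(=O)(=O)c2ccc(C)cc2)c(OC)c1 | intermediate
7 | (1S,2R,3R,4R)-1-(trimethylsilyloxy) 4-mesylate | Cc1ccc(cc1)S(=O)(=O)Oc1ccc(cc1OC)[C@@H](O[Si](C)(C)C)[C@H](C)[C@@H](C)[C@@H](OS(C)(=O)=O)c1ccc(OS(=O)(=O)c2ccc(C)cc2)c(OC)c1 | intermediate (not isolated)
8 | potassium (1S,2R,3R,4R)-4-(mesyloxy)butan-1-olate | Cc1ccc(cc1)S(=O)(=O)Oc1ccc(cc1OC)[C@@H]([O-])[C@H](C)[C@@H](C)[C@@H](OS(C)(=O)=O)c1ccc(OS(=O)(=O)c2ccc(C)cc2)c(OC)c1.[K+] | intermediate (not isolated)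
9 | (2S,3R,4R,5S)-3,4-dimethyl-2,5-bis[3-methoxy-4-(tosyloxy)phenyl]tetrahydrofuran | Cc1ccc(cc1)S(=O)(=O)Oc1ccc(cc1OC)[C@H]1O[C@H](c2ccc(OS(=O)(=O)c3ccc(C)cc3)c(OC)c2)[C@H](C)[C@H]1C | intermediate
10 | 4,4'-[(2S,3R,4R,5S)-3,4-dimethyltetrahydrofuran-2,5-diyl]bis(2-methoxyphenol) | Oc1ccc(cc1OC)[C@H]1O[C@H](c2ccc(O)c(OC)c2)[C@H](C)[C@H]1C | intermediate
11 | ethyl (S)-lactate | C[C@H](O)C(=O)OCC | starting material
12 | (S)-2-hydroxy-1-(pyrrolidin-1-yl)propan-1-one | C[C@H](O)C(=O)N1CCCC1 | intermediate
13 | 3,4-dimethoxyphenylmagnesium bromide | COc1ccc([Mg]Br)cc1OC | starting material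
14 | (S)-1-(3,4-dimethoxyphenyl)-2-hydroxypropan-1-one | C[C@H](O)C(=O)c1ccc(OC)c(OC)c1 | intermediate
15 | (S)-1-(3,4-dimethoxyphenyl)-1-oxopropan-2-yl 4-methylbenzenesulfonate | C[C@H](OS(=O)(=O)c1ccc(C)cc1)C(=O)c1ccc(OC)c(OC)c1 | intermediate
16 | (R)-1-(3,4-dimethoxyphenyl)-2-{4-[(2S,3R,4R,5S)-5-(4-hydroxy-3-methoxyphenyl)-3,4-dimethyltetrahydrofuran-2-yl]-2-methoxyphenoxy}propan-1-one | COc1ccc(C(=O)[C@@H](C)Oc2ccc([C@H]3O[C@H](c4ccc(O)c(OC)c4)[C@H](C)[C@H]3C)cc2OC)cc1OC | intermediate (not isolated)
17 | (R)-1-(3,4-dimethoxyphenyl)-2-{4-[(2S,3R,4R,5S)-5-(3,4-dimethoxyphenyl)-3,4-dimethyltetrahydrofuran-2-yl]-2-methoxyphenoxy}propan-1-one | COc1ccc(C(=O)[C@@H](C)Oc2ccc([C@H]3O[C@H](c4ccc(OC)c(OC)c4)[C@H](C)[C@H]3C)cc2OC)cc1OC | intermediate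
18 | (1R,2R)-1-(3,4-dimethoxyphenyl)-2-{4-[(2S,3R,4R,5S)-5-(3,4-dimethoxyphenyl)-3,4-dimethyltetrahydrofuran-2-yl]-2-methoxyphenoxy}propan-1-ol | COc1ccc([C@@H](O)[C@@H](C)Oc2ccc([C@H]3O[C@H](c4ccc(OC)c(OC)c4)[C@H](C)[C@H]3C)cc2OC)cc1OC | target

**Count and risks**

Total step count: 11. Longest linear sequence: 8 (steps 1–6, 10, 11).

Most likely to fail:

Step 5. The intermolecular SN2 by silanolate may lose to E2 (styrene) or to attack at sulfur, which would give retention and the 2,3-cis-3,4-trans-4,5-trans isomer. Early loss of an aryl tosylate would open a quinone methide path and scramble C7. The fallback sets out from 6 and splits the two inversions. CsOAc (1.0 equiv), 18-crown-6, toluene, 40 °C displaces one mesylate with inversion to give the (1S)-acetate (4R)-mesylate F1 (statistical; unreacted 6 is recycled). K2CO3 in MeOH–THF at 0 °C → rt then removes the acetyl group, and the alkoxide 8 closes onto the remaining mesylate with inversion. The route is rejoined at 9.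

Step 3. The reagent-controlled reduction must override substrate bias in the (2S,3S) half, and the diastereomeric diols must separate. The γ-hydroxy ketone may also rest as a lactol and stall. The fallback sets out from 4: LiBH(s-Bu)3, THF, −78 °C reduces both carbonyls under Felkin–Anh substrate control to the racemic anti,anti-diol, that is 5 together with its mirror image, the (1S,2S,3S,4S)-diol F2. Preparative chromatography on a chiral stationary phase (amylose carbamate, supercritical CO2/MeOH) then gives 5, where the route is rejoined.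

Step 10. Base may partly racemise 15 or epimerise C8'' of 16, and the mono-alkylation is statistical. The fallback sets out from 10 and 14 (step 9 is then not needed): Mitsunobu etherification (PPh3, DIAD, THF, 0 °C) joins them under neutral conditions with SN2 inversion at the activated α-keto carbinol to give 16, now isolated. MeI, K2CO3, acetone, rt then gives 17, where the route is rejoined. This makes no new compound (F0).

Further compounds
F1 | step 5 | (1S,2R,3R,4R)-4-(methanesulfonyloxy)-2,3-dimethyl-1,4-bis[3-methoxy-4-(tosyloxy)phenyl]butyl acetate | Cc1ccc(cc1)S(=O)(=O)Oc1ccc(cc1OC)[C@@H](OC(C)=O)[C@H](C)[C@@H](C)[C@@H](OS(C)(=O)=O)c1ccc(OS(=O)(=O)c2ccc(C)cc2)c(OC)c1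
F2 | step 3 | (1S,2S,3S,4S)-2,3-dimethyl-1,4-bis[3-methoxy-4-(tosyloxy)phenyl]butane-1,4-diol | Cc1ccc(cc1)S(=O)(=O)Oc1ccc(cc1OC)[C@@H](O)[C@@H](C)[C@H](C)[C@H](O)c1ccc(OS(=O)(=O)c2ccc(C)cc2)c(OC)c1
F0 | step 10 | none | none
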